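**Strategy**

Everything rests on cutting the benzene ring of the phthalide at C3a–C4 and C7–C7a. A thermal [4+2] cycloaddition of a chiral 4-silyloxy alk-2-ynoate with 1,1-dimethoxy-3-silyloxybutadiene, followed by loss of methanol, builds the whole arene in one operation and delivers C7–OMe and C5–OH already differentiated. The step exploits the 1,3-dioxygenated carbons C4–C7 of the benzo ring, which map onto the diene, and the adjacent pair C7a/C3a carrying the lactone carbons C1 and C3, which map onto the alkyne. The precursor is a C18 ynoate holding C1 as methyl ester, the C3 stereocentre, and the full C1'–C14' chain with its ketone as a dioxolane and both hydroxyls as silyl ethers.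

Key step: step 11

Remark on the structures: the target is (3S,13'S), and the same centres are C4 (S) and C17 (S) in the ynoate. The descriptor at that carbon stays S from alkyne to arene to lactone because the priority order O > sp or sp2 carbon > CH2 holds throughout. No structure needed correction.

Remark on the design: an undecenyl chain is used so that one ozonolysis unmasks the aldehyde. The last step is run in aqueous acid, not in an alcohol, so that the C10' ketone and C13' hydroxyl are not trapped as a cyclic methyl ketal.

Assumption: (R,R)-ProPhenol is taken as the ligand antipode that directs alkynyl addition to the Re face of an unbranched aliphatic aldehyde. The configuration of the product of step 6 is to be checked by Mosher ester analysis, and (S,S)-ProPhenol is used with nothing else changed if the sense is the reverse.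

**Route**

Step 1
Reactants: 1 (S)-γ-valerolactone [(5S)-5-methyloxolan-2-one]
Product: 2 (4S)-4-hydroxy-N-methoxy-N-methylpentanamide
Conditions: MeNH(OMe)·HCl, AlMe3, CH2Cl2, 0 °C → rt; aq. potassium sodium tartrate work-up; crude used at once
Reagents that add atoms: N,O-dimethylhydroxylamine hydrochloride, CNOC.Cl
Why: Weinreb aminolysis, in which the chloro(methyl)aluminium amide opens the lactone by acyl–oxygen cleavage, so the carbinol carbon is not involved and stays S.

Step 2
Reactants: 2 (4S)-4-hydroxy-N-methoxy-N-methylpentanamide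
Product: 3 (4S)-4-(tert-butyldimethylsilyloxy)-N-methoxy-N-methylpentanamide
Conditions: TBSCl, imidazole, DMF, rt
Reagents that add atoms: tert-butyldimethylsilyl chloride, CC(C)(C)[Si](C)(C)Cl
Why: Imidazole-promoted silylation of a secondary alcohol, done at once because the free hydroxy amide slowly reverts to the lactone, and the ether keeps an alkoxide out of the Grignard step.

Step 3
Reactants: 3 (4S)-4-(tert-butyldimethylsilyloxy)-N-methoxy-N-methylpentanamide; 4 11-bromoundec-1-ene
Product: 6 (2S)-2-(tert-butyldimethylsilyloxy)hexadec-15-en-5-one, via undec-10-enylmagnesium bromide 5 (not isolated)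
Conditions: 4, Mg, I2 (cat.), THF, 40 °C; then 3, THF, 0 °C; aq. NH4Cl
Reagents that add atoms: none
Why: Grignard addition to a Weinreb amide stops at the ketone because the five-membered magnesium chelate of the tetrahedral adduct survives until work-up, and the silyl ether and the remote alkene are inert.

Step 4
Reactants: 6 (2S)-2-(tert-butyldimethylsilyloxy)hexadec-15-en-5-one
Product: 7 2-[(3S)-3-(tert-butyldimethylsilyloxy)butyl]-2-(undec-10-en-1-yl)-1,3-dioxolane
Conditions: Me3SiOCH2CH2OSiMe3, TMSOTf (5 mol %), CH2Cl2, −78 → −20 °C; pyridine quench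
Reagents that add atoms: 1,2-bis(trimethylsilyloxy)ethane, C[Si](C)(C)OCCO[Si](C)(C)C
Why: Noyori ketalisation, driven by formation of hexamethyldisiloxane and run cold without free protic acid, keeps the silyl ether and shields the ketone from the organozinc step and from the electron-rich diene.

Step 5
Reactants: 7 2-[(3S)-3-(tert-butyldimethylsilyloxy)butyl]-2-(undec-10-en-1-yl)-1,3-dioxolane
Product: 9 10-{2-[(3S)-3-(tert-butyldimethylsilyloxy)butyl]-1,3-dioxolan-2-yl}decanal, via secondary ozonide 8 (not isolated)
Conditions: O3, CH2Cl2, −78 °C; then PPh3, −78 °C → rt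
Reagents that add atoms: ozone, [O-][O+]=O
Why: Ozonolysis with reductive work-up (Criegee mechanism, phosphine reduction of the ozonide) cuts off the terminal carbon as formaldehyde and leaves the aldehyde, while the ketal, which has no acetal C–H, and the silyl ether do not react.

Step 6
Reactants: 9 10-{2-[(3S)-3-(tert-butyldimethylsilyloxy)butyl]-1,3-dioxolan-2-yl}decanal; 10 methyl propiolate
Product: 12 methyl (4S,17S)-17-(tert-butyldimethylsilyloxy)-14,14-(ethylenedioxy)-4-hydroxyoctadec-2-ynoate, via methylzinc propiolate 11 (not isolated)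
Conditions: 10 (3 equiv), Me2Zn (3 equiv), (R,R)-ProPhenol [2,6-bis{[(2R)-2-(hydroxydiphenylmethyl)pyrrolidin-1-yl]methyl}-4-methylphenol, 20 mol %], Ph3P=O (40 mol %), toluene, 0 °C; then 9 added slowly, 4 °C; aq. NH4Cl
Reagents that add atoms: none
Why: Zinc–ProPhenol catalysed asymmetric alkynylation, in which the methylzinc acetylide of the propiolate adds to the zinc-bound aldehyde inside the chiral dinuclear pocket from the Re face, which sets C4 as S, and the mild organozinc reagents do not touch the ester, ketal or silyl ether.

Step 7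
Reactants: 12 methyl (4S,17S)-17-(tert-butyldimethylsilyloxy)-14,14-(ethylenedioxy)-4-hydroxyoctadec-2-ynoate
Product: 13 methyl (4S,17S)-4,17-bis(tert-butyldimethylsilyloxy)-14,14-(ethylenedioxy)octadec-2-ynoate
Conditions: TBSCl, imidazole, DMF, 0 °C → rt
Reagents that add atoms: tert-butyldimethylsilyl chloride, CC(C)(C)[Si](C)(C)Cl
Why: Silylation of the propargylic alcohol under weakly basic conditions that should not isomerise the 4-oxygenated ynoate, and the ether keeps the hydroxyl from quenching the silyl ketene acetal diene in the key step.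

Step 8
Reactants: 14 acetyl chloride; 15 1,1-dichloroethene
Product: 17 4,4-dichlorobut-3-en-2-one, via 4,4,4-trichlorobutan-2-one 16 (not isolated)
Conditions: AlCl3, CH2Cl2, 0 °C → rt; ice water; distillation (loss of HCl)
Reagents that add atoms: none
Why: Friedel–Crafts-type acylation of an alkene, in which the acylium–AlCl3 complex adds to the CH2 terminus, chloride capture gives the trichloro ketone, and loss of HCl leaves the conjugated dichlorovinyl ketone.

Step 9
Reactants: 17 4,4-dichlorobut-3-en-2-one
Product: 19 4,4-dimethoxybut-3-en-2-one, via 4-chloro-4-methoxybut-3-en-2-one 18 (not isolated)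
Conditions: NaOMe (2.1 equiv), MeOH, 0 °C → rt
Reagents that add atoms: sodium methoxide, [Na+].[O-]C
Why: Two successive conjugate addition–elimination steps (nucleophilic vinylic substitution) replace both β-chlorides of the enone by methoxide to give the ketene acetal.

Step 10
Reactants: 19 4,4-dimethoxybut-3-en-2-one
Product: 20 1,1-dimethoxy-3-(trimethylsilyloxy)buta-1,3-diene
Conditions: TMSCl, Et3N, ZnCl2 (cat.), toluene, 40 °C; filtration; distillation under reduced pressure
Reagents that add atoms: chlorotrimethylsilane, C[Si](C)(C)Cl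
Why: Soft enolisation and O-silylation of the methyl ketone, its only enolisable position, gives the 2-silyloxy diene, which is distilled so that no amine or amine salt reaches the cycloaddition.

Step 11
Reactants: 13 methyl (4S,17S)-4,17-bis(tert-butyldimethylsilyloxy)-14,14-(ethylenedioxy)octadec-2-ynoate; 20 1,1-dimethoxy-3-(trimethylsilyloxy)buta-1,3-diene
Product: 23 methyl 2-[(1S,14S)-1,14-bis(tert-butyldimethylsilyloxy)-11,11-(ethylenedioxy)pentadecyl]-4-hydroxy-6-methoxybenzoate, via cyclohexa-1,4-diene cycloadduct 21 (not isolated), via aryl trimethylsilyl ether 22 (not isolated)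
Conditions: 20 (3 equiv), toluene, 110 °C, sealed tube; then MeOH, K2CO3 (cat.), rt
Reagents that add atoms: none
Why: The reaction is a thermal, concerted but asynchronous normal-demand [4+2] cycloaddition in which the CH2 terminus of the diene (largest HOMO coefficient) bonds to the ynoate β-carbon (future C3a, forming C3a–C4) and the acetal carbon bonds to the α-carbon (future C7a, forming C7–C7a); the 1,4-cyclohexadiene 21 then aromatises by 1,4-elimination of methanol to 22, and methanolysis of the labile aryl silyl ether frees the C5 phenol. The closest known reaction type is the Diels–Alder benzannulation of 1,1-dialkoxy-3-silyloxybutadienes with alk-2-ynoates, which gives 6-substituted 4-hydroxy-2-methoxybenzoates. The one new ring, the six-membered carbocycle, closes by intermolecular [4+2] cycloaddition, both ring bonds being made in the same step. No stereocentre is formed; C4 of the ynoate (future C3) and C17 are spectators, and C4 is guarded against its only plausible loss, base-induced alkyne–allene isomerisation, by heating without base and with amine-free diene. The step needs regioselectivity (methoxy ortho to the ester), which is secured by matched polarisation: the ester is the only acceptor on the alkyne and both donor groups of the diene push electron density to the same CH2 terminus. It also needs chemoselectivity, which the neutral thermal conditions should provide, since the silyl ethers, the dioxolane and the ester have no pathway to react.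

Step 12
Reactants: 23 methyl 2-[(1S,14S)-1,14-bis(tert-butyldimethylsilyloxy)-11,11-(ethylenedioxy)pentadecyl]-4-hydroxy-6-methoxybenzoate
Product: 25 (3S)-5-hydroxy-3-[(13S)-13-hydroxy-10-oxotetradecyl]-7-methoxy-2-benzofuran-1(3H)-one, via triol keto ester 24 (not isolated)
Conditions: 2 M aq. HCl, THF, rt → 40 °C
Reagents that add atoms: water, O
Why: Acid hydrolysis cleaves both silyl ethers and the dioxolane, and the freed benzylic hydroxyl closes the five-membered lactone onto the neighbouring methyl ester (intramolecular transesterification, 5-exo-trig) with loss of methanol; no C–O bond at C3 or C13' is broken, so both centres keep their configuration, and the aqueous medium leaves the 1,4-hydroxy ketone in its open form.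

**Compound list**

1 | (S)-γ-valerolactone, (5S)-5-methyloxolan-2-one | O=C1CC[C@H](C)O1 | starting material
2 | (4S)-4-hydroxy-N-methoxy-N-methylpentanamide | CON(C)C(=O)CC[C@H](C)O | intermediate
3 | (4S)-4-(tert-butyldimethylsilyloxy)-N-methoxy-N-methylpentanamide | CON(C)C(=O)CC[C@H](C)O[Si](C)(C)C(C)(C)C | intermediate
4 | 11-bromoundec-1-ene | C=CCCCCCCCCCBr | starting material
5 | undec-10-enylmagnesium bromide | C=CCCCCCCCCC[Mg]Br | intermediate
6 | (2S)-2-(tert-butyldimethylsilyloxy)hexadec-15-en-5-one | C=CCCCCCCCCCC(=O)CC[C@H](C)O[Si](C)(C)C(C)(C)C | intermediate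
7 | 2-[(3S)-3-(tert-butyldimethylsilyloxy)butyl]-2-(undec-10-en-1-yl)-1,3-dioxolane | C=CCCCCCCCCCC1(OCCO1)CC[C@H](C)O[Si](C)(C)C(C)(C)C | intermediate
8 | 3-(9-{2-[(3S)-3-(tert-butyldimethylsilyloxy)butyl]-1,3-dioxolan-2-yl}nonyl)-1,2,4-trioxolane (secondary ozonide, both epimers at the trioxolane carbon) | C1OC(OO1)CCCCCCCCCC2(OCCO2)CC[C@H](C)O[Si](C)(C)C(C)(C)C | intermediate
9 | 10-{2-[(3S)-3-(tert-butyldimethylsilyloxy)butyl]-1,3-dioxolan-2-yl}decanal | O=CCCCCCCCCCC1(OCCO1)CC[C@H](C)O[Si](C)(C)C(C)(C)C | intermediate
10 | methyl propiolate | C#CC(=O)OC | starting material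
11 | methyl 3-(methylzincio)prop-2-ynoate (methylzinc propiolate) | COC(=O)C#C[Zn]C | intermediate
12 | methyl (4S,17S)-17-(tert-butyldimethylsilyloxy)-14,14-(ethylenedioxy)-4-hydroxyoctadec-2-ynoate | COC(=O)C#C[C@@H](O)CCCCCCCCCC1(OCCO1)CC[C@H](C)O[Si](C)(C)C(C)(C)C | intermediate
13 | methyl (4S,17S)-4,17-bis(tert-butyldimethylsilyloxy)-14,14-(ethylenedioxy)octadec-2-ynoate | COC(=O)C#C[C@@H](O[Si](C)(C)C(C)(C)C)CCCCCCCCCC1(OCCO1)CC[C@H](C)O[Si](C)(C)C(C)(C)C | intermediate
14 | acetyl chloride | CC(=O)Cl | starting material
15 | 1,1-dichloroethene | C=C(Cl)Cl | starting material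
16 | 4,4,4-trichlorobutan-2-one | CC(=O)CC(Cl)(Cl)Cl | intermediate
17 | 4,4-dichlorobut-3-en-2-one | CC(=O)C=C(Cl)Cl | intermediate
18 | 4-chloro-4-methoxybut-3-en-2-one | CC(=O)C=C(Cl)OC | intermediate
19 | 4,4-dimethoxybut-3-en-2-one | CC(=O)C=C(OC)OC | intermediate
20 | 1,1-dimethoxy-3-(trimethylsilyloxy)buta-1,3-diene | COC(OC)=CC(=C)O[Si](C)(C)C | intermediate
21 | methyl 2-[(1S,14S)-1,14-bis(tert-butyldimethylsilyloxy)-11,11-(ethylenedioxy)pentadecyl]-6,6-dimethoxy-4-(trimethylsilyloxy)cyclohexa-1,4-diene-1-carboxylate | COC(=O)C1=C([C@@H](O[Si](C)(C)C(C)(C)C)CCCCCCCCCC2(OCCO2)CC[C@H](C)O[Si](C)(C)C(C)(C)C)CC(O[Si](C)(C)C)=CC1(OC)OC | intermediate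
22 | methyl 2-[(1S,14S)-1,14-bis(tert-butyldimethylsilyloxy)-11,11-(ethylenedioxy)pentadecyl]-6-methoxy-4-(trimethylsilyloxy)benzoate | COC(=O)c1c(OC)cc(O[Si](C)(C)C)cc1[C@@H](O[Si](C)(C)C(C)(C)C)CCCCCCCCCC1(OCCO1)CC[C@H](C)O[Si](C)(C)C(C)(C)C | intermediate
23 | methyl 2-[(1S,14S)-1,14-bis(tert-butyldimethylsilyloxy)-11,11-(ethylenedioxy)pentadecyl]-4-hydroxy-6-methoxybenzoate | COC(=O)c1c(OC)cc(O)cc1[C@@H](O[Si](C)(C)C(C)(C)C)CCCCCCCCCC1(OCCO1)CC[C@H](C)O[Si](C)(C)C(C)(C)C | intermediate
24 | methyl 2-[(1S,14S)-1,14-dihydroxy-11-oxopentadecyl]-4-hydroxy-6-methoxybenzoate | COC(=O)c1c(OC)cc(O)cc1[C@@H](O)CCCCCCCCCC(=O)CC[C@H](C)O | intermediate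
25 | (3S)-5-hydroxy-3-[(13S)-13-hydroxy-10-oxotetradecyl]-7-methoxy-2-benzofuran-1(3H)-one (CNP0341577.2) | COc1cc(O)cc2c1C(=O)O[C@H]2CCCCCCCCCC(=O)CC[C@H](C)O | target

**Step count and risks**

Total steps: 12. Longest linear sequence: 9 (steps 1 to 7, then 11 and 12); the diene branch is 3 steps (8 to 10).

Steps most likely to fail:

1. Step 11. The cycloaddition at the β-branched ynoate may be slow, so that the acyclic ketene-acetal diene is used up by thermal decomposition and protodesilylation before it adds. The fallback is an Alder–Rickert sequence that sets out from 13 and comes back at 22. Commercial 3-methoxycyclohex-2-en-1-one is deprotonated at the α' carbon with lithium diisopropylamide and silylated with TMSCl (THF, −78 °C) to give 1-methoxy-3-(trimethylsilyloxy)cyclohexa-1,3-diene F1, a diene locked s-cis that tolerates long heating. Heating F1 with 13 (xylene, 150 to 180 °C, sealed tube) should give methyl 3-[(1S,14S)-1,14-bis(tert-butyldimethylsilyloxy)-11,11-(ethylenedioxy)pentadecyl]-1-methoxy-5-(trimethylsilyloxy)bicyclo[2.2.2]octa-2,5-diene-2-carboxylate F2 with the same regiochemical pairing (enol ether CH terminus to the β-carbon, methoxy-bearing carbon to the α-carbon). F2 should lose ethene by retro-[4+2] under the same conditions to give 22, which is methanolysed to 23 as in step 11.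

2. Step 6. Facial selectivity may be insufficient for an unbranched aliphatic aldehyde, or the aldehyde may self-condense under the zinc conditions; a minor C4 epimer would be a remote diastereomer that is hard to remove. The fallback sets out from 9 and comes back at 12. Methyl propiolate 10 is deprotonated with LiN(SiMe3)2 (THF, −78 °C) to methyl 3-lithioprop-2-ynoate F3, which adds to 9 to give methyl (17S)-17-(tert-butyldimethylsilyloxy)-14,14-(ethylenedioxy)-4-hydroxyoctadec-2-ynoate as a mixture of C4 epimers F4. Dess–Martin periodinane (CH2Cl2, NaHCO3, 0 °C) oxidises F4 to methyl (17S)-17-(tert-butyldimethylsilyloxy)-14,14-(ethylenedioxy)-4-oxooctadec-2-ynoate F5. Midland reduction of F5 with (S)-Alpine-Borane (B-isopinocampheyl-9-borabicyclo[3.3.1]nonane from (−)-α-pinene, THF, rt) transfers hydride through a boat-like six-membered transition state and should give the (4S) alcohol 12; the ketal is needed here because the reagents would otherwise meet a second ketone.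

3. Step 12. One-pot acid unmasking may stall at partly protected stages (the hindered benzylic silyl ether or the dioxolane), or the 1,4-hydroxy ketone may dehydrate to a cyclic enol ether on long exposure to acid. The fallback sets out from 23 and comes back at 25 in two separate operations. Tetrabutylammonium fluoride (THF, 0 °C → rt) cleaves both silyl ethers, and the benzylic alkoxide lactonises onto the ester under these basic conditions to give (3S)-5-hydroxy-3-(9-{2-[(3S)-3-hydroxybutyl]-1,3-dioxolan-2-yl}nonyl)-7-methoxy-2-benzofuran-1(3H)-one F6. Pyridinium p-toluenesulfonate in acetone/water (50 °C) then removes the dioxolane under nearly neutral conditions to give 25.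

**Further compounds**

F1 | step 11 | 1-methoxy-3-(trimethylsilyloxy)cyclohexa-1,3-diene | COC1=CC(O[Si](C)(C)C)=CCC1
F2 | step 11 | methyl 3-[(1S,14S)-1,14-bis(tert-butyldimethylsilyloxy)-11,11-(ethylenedioxy)pentadecyl]-1-methoxy-5-(trimethylsilyloxy)bicyclo[2.2.2]octa-2,5-diene-2-carboxylate (both bridgehead diastereomers) | COC(=O)C1=C([C@@H](O[Si](C)(C)C(C)(C)C)CCCCCCCCCC3(OCCO3)CC[C@H](C)O[Si](C)(C)C(C)(C)C)C2CCC1(OC)C=C2O[Si](C)(C)C
F3 | step 6 | methyl 3-lithioprop-2-ynoate | COC(=O)C#C[Li]
F4 | step 6 | methyl (17S)-17-(tert-butyldimethylsilyloxy)-14,14-(ethylenedioxy)-4-hydroxyoctadec-2-ynoate (C4 epimers) | COC(=O)C#CC(O)CCCCCCCCCC1(OCCO1)CC[C@H](C)O[Si](C)(C)C(C)(C)C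
F5 | step 6 | methyl (17S)-17-(tert-butyldimethylsilyloxy)-14,14-(ethylenedioxy)-4-oxooctadec-2-ynoate | COC(=O)C#CC(=O)CCCCCCCCCC1(OCCO1)CC[C@H](C)O[Si](C)(C)C(C)(C)C
F6 | step 12 | (3S)-5-hydroxy-3-(9-{2-[(3S)-3-hydroxybutyl]-1,3-dioxolan-2-yl}nonyl)-7-methoxy-2-benzofuran-1(3H)-one | COc1cc(O)cc2c1C(=O)O[C@H]2CCCCCCCCCC1(OCCO1)CC[C@H](C)O
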